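**Strategy.** The target is the furanoid (5,8-epoxide) of a C30 apo-carotenal; in carotenoid numbering the ring closed last is the 2,5-dihydrofuran O–C5–C6=C7–C8. That ring is an isomer of an α-hydroxyallene (C5–OH beside a C6=C7=C8 axis), so it is closed by gold-catalysed 5-endo cycloisomerisation of a C15 allenyl carbinol, which forms the C8–O bond and converts the allene axis into the C8 stereocentre in one operation. The axis arises by anti SN2' hydride opening of a propargylic 5,6-epoxide placed syn to the C3 hydroxyl, the only stereocentre set by catalysis (transfer hydrogenation of ketoisophorone). The polyenal is then attached by Horner–Wadsworth–Emmons coupling.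

Key step: step 9

Remark: positions are given in carotenoid numbering (ring C1–C6 with C3–OH and C5 bearing the methyl and the ring oxygen; chain C7–C15, C15'–C8'). The target is read as all-E, (3R,5R,8R), with the C3 hydroxyl cis to the ring oxygen. Ketoisophorone, the E-enynol, the C10 dialdehyde and the C5 phosphonate ester are taken as purchasable. In allene SMILES the hydrogen on C8 is written explicitly.

**Step 1**
Reactants: 1 ketoisophorone (2,6,6-trimethylcyclohex-2-ene-1,4-dione)
Product: 2 (R)-phorenol, (4R)-4-hydroxy-2,6,6-trimethylcyclohex-2-en-1-one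
Conditions: RuCl[(R,R)-TsDPEN](p-cymene) (1 mol%), i-PrOH, rt
Reagents that add atoms: none
Why: Asymmetric transfer hydrogenation (Noyori type) should reduce only the unhindered enone carbonyl (the other is flanked by a quaternary carbon), and the (R,R)-ligand, with the alkenyl π-substituent taking the place of the aryl group of aryl ketones, should give the (R)-carbinol that becomes C3.

**Step 2**
Reactants: 2 (R)-phorenol
Product: 3 (4R)-2,6,6-trimethyl-4-(triethylsilyloxy)cyclohex-2-en-1-one
Conditions: Et3SiCl, imidazole, CH2Cl2, 0 °C → rt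
Reagents that add atoms: chlorotriethylsilane, CC[Si](Cl)(CC)CC
Why: Silyl ether formation masks the hydroxyl for the hydride and triflation chemistry and touches no stereocentre.

**Step 3**
Reactants: 3 silyl ether of (R)-phorenol
Product: 5 (4S)-2,6,6-trimethyl-4-(triethylsilyloxy)cyclohex-1-en-1-yl trifluoromethanesulfonate, via lithium enolate 4 (not isolated)
Conditions: LiBH(s-Bu)3 (L-Selectride), THF, −78 °C; then PhNTf2, −78 °C → rt
Reagents that add atoms: N-phenylbis(trifluoromethanesulfonimide), O=S(=O)(N(c1ccccc1)S(=O)(=O)C(F)(F)F)C(F)(F)F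
Why: Conjugate reduction of the β-unsubstituted enone by the bulky borohydride (1,2-attack is blocked by the gem-dimethyl and α-methyl groups) should give the tetrasubstituted enolate regiospecifically, which is trapped as the enol triflate (reductive enolate triflation) without touching the carbinol centre.

**Step 4**
Reactants: 6 (2E)-3-methylpent-2-en-4-yn-1-ol
Product: 7 tert-butyl{[(2E)-3-methylpent-2-en-4-yn-1-yl]oxy}diphenylsilane
Conditions: t-BuPh2SiCl, imidazole, DMF, rt
Reagents that add atoms: tert-butyl(chloro)diphenylsilane, CC(C)(C)[Si](Cl)(c1ccccc1)c1ccccc1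
Why: Silylation of the primary allylic alcohol gives a robust ether that keeps the vanadium catalyst of step 7 away from the C9=C10 alkene.

**Step 5**
Reactants: 5 enol triflate; 7 enyne silyl ether
Product: 8 triethyl{[(1S)-4-[(3E)-5-(tert-butyldiphenylsilyloxy)-3-methylpent-3-en-1-yn-1-yl]-3,5,5-trimethylcyclohex-3-en-1-yl]oxy}silane
Conditions: Pd(PPh3)4 (5 mol%), CuI (10 mol%), i-Pr2NH, DMF, rt
Reagents that add atoms: none
Why: Sonogashira coupling of the hindered enol triflate with the terminal alkyne joins C6 to C7 and brings in all fifteen carbons with the E C9=C10 bond already in place.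

**Step 6**
Reactants: 8 bis-silyl dienyne
Product: 9 (1S)-4-[(3E)-5-(tert-butyldiphenylsilyloxy)-3-methylpent-3-en-1-yn-1-yl]-3,5,5-trimethylcyclohex-3-en-1-ol
Conditions: pyridinium p-toluenesulfonate (cat.), MeOH/CH2Cl2, 0 °C → rt
Reagents that add atoms: none
Why: Acid-catalysed methanolysis should remove the secondary triethylsilyl ether much faster than the bulky primary tert-butyldiphenylsilyl ether, freeing the C3 hydroxyl as directing group.

**Step 7**
Reactants: 9 homoallylic alcohol
Product: 10 (1R,3R,6R)-6-[(3E)-5-(tert-butyldiphenylsilyloxy)-3-methylpent-3-en-1-yn-1-yl]-1,5,5-trimethyl-7-oxabicyclo[4.1.0]heptan-3-ol (5,6-epoxide cis to the C3 hydroxyl; 3R,5R,6R in carotenoid numbering)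
Conditions: VO(acac)2 (5 mol%), t-BuOOH (decane solution), CH2Cl2, 0 °C → rt
Reagents that add atoms: tert-butyl hydroperoxide, CC(C)(C)OO
Why: In this vanadium-catalysed hydroxyl-directed epoxidation the homoallylic C3–OH binds the metal peroxide and delivers oxygen to its own face of C5=C6, setting C5 and C6 cis to the hydroxyl, while the C9=C10 alkene and the alkyne, which lack a free hydroxyl, are left alone.

**Step 8**
Reactants: 10 propargylic epoxide
Product: 12 allenic diol (1R,3R)-6-[(3E)-5-(tert-butyldiphenylsilyloxy)-3-methylpenta-1,3-dien-1-ylidene]-1,5,5-trimethylcyclohexane-1,3-diol of aS axis (chain on the face of the C5 oxygen; H-8 on the face of the C5 methyl), via silyl ether 11 (not isolated)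
Conditions: (IPr)CuCl (5 mol%), NaOt-Bu (5 mol%), (EtO)2MeSiH, toluene, 0 °C; then K2CO3 (cat.), MeOH
Reagents that add atoms: none
Why: Copper hydride SN2' reduction of a propargyl oxirane (syn hydrocupration with H to C8 and Cu to C7, then anti β-alkoxide elimination) delivers hydride anti to the departing epoxide oxygen, so the C6 configuration is translated into the aS axis; the carbene ligand suppresses over-reduction and the O-silyl ether is cleaved in the methanolic work-up.

**Step 9**
Reactants: 12 allenic diol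
Product: 13 (2R,6R,7aR)-2-[(2E)-4-(tert-butyldiphenylsilyloxy)but-2-en-2-yl]-4,4,7a-trimethyl-2,4,5,6,7,7a-hexahydro-1-benzofuran-6-ol
Conditions: AuCl3 (2 mol%), THF, 0 °C → rt
Reagents that add atoms: none
Why: The trivalent gold salt coordinates the C7=C8 bond of the allene, the C5 hydroxyl adds to C8 anti to gold to give a σ-vinylgold species at C7, and protodeauration releases the 2,5-dihydrofuran and the catalyst. The closest known reaction type is the gold-catalysed cycloisomerisation of α-hydroxyallenes to 2,5-dihydrofurans. The ring (O, C5, C6, C7, C8) closes in the 5-endo-trig mode with C–O bond formation at the allene terminus. C8 is the only new stereocentre and is controlled by the allene axis (axis-to-centre transfer): oxygen attacks within the plane of C1–C6–C5 while H and the C9 chain on C8 stay above and below it, so the chain, which lies on the 5-oxygen face in 12, ends trans to the C5 methyl (8R). The step needs chemoselectivity for the 5-OH over the 3-OH, secured because only the 5-OH is α to the allene, and configurational integrity of the doubly allylic C8–O bond, secured by low catalyst loading in THF and by a short, silyl-protected side chain that makes reionisation slow.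

**Step 10**
Reactants: 13 furanoid silyl ether
Product: 14 (2R,6R,7aR)-2-[(2E)-4-hydroxybut-2-en-2-yl]-4,4,7a-trimethyl-2,4,5,6,7,7a-hexahydro-1-benzofuran-6-ol
Conditions: Bu4NF, THF, 0 °C
Reagents that add atoms: none
Why: Fluoride cleaves the Si–O bond under basic, non-acidic conditions that should leave the acid-labile allylic ring ether and C8 untouched.

**Step 11**
Reactants: 14 furanoid diol
Product: 15 (2E)-3-[(2R,6R,7aR)-6-hydroxy-4,4,7a-trimethyl-2,4,5,6,7,7a-hexahydro-1-benzofuran-2-yl]but-2-enal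
Conditions: MnO2, CH2Cl2, rt
Reagents that add atoms: none
Why: MnO2 oxidises only the primary allylic alcohol (allylic oxidation) and leaves the saturated secondary C3 hydroxyl and C8 alone.

**Step 12**
Reactants: 16 (2E,4E,6E)-2,7-dimethylocta-2,4,6-trienedial (3 equiv); 17 ethyl (2E)-4-(diethoxyphosphoryl)-2-methylbut-2-enoate
Product: 19 ethyl (2E,4E,6E,8E,10E)-2,6,11-trimethyl-12-oxododeca-2,4,6,8,10-pentaenoate, via sodium phosphonate 18 (not isolated)
Conditions: NaN(SiMe3)2, THF, −78 °C; then addition to 16, −78 → 0 °C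
Reagents that add atoms: none
Why: Horner–Wadsworth–Emmons olefination with the anion added to an excess of the symmetrical dialdehyde should stop at mono-olefination and give the E C11'=C12' bond, the E C9'=C10' bond being carried by the reagent.

**Step 13**
Reactants: 19 C15 aldehyde ester
Product: 20 ethyl (2E,4E,6E,8E,10E)-12-hydroxy-2,6,11-trimethyldodeca-2,4,6,8,10-pentaenoate
Conditions: NaBH4, MeOH/THF, −20 °C
Reagents that add atoms: none
Why: Borohydride 1,2-reduction is chemoselective for the aldehyde in the presence of the conjugated ester.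

**Step 14**
Reactants: 20 C15 hydroxy ester
Product: 22 ethyl (2E,4E,6E,8E,10E)-12-(diethoxyphosphoryl)-2,6,11-trimethyldodeca-2,4,6,8,10-pentaenoate, via allylic bromide 21 (not isolated)
Conditions: PBr3, pyridine (cat.), Et2O, −10 °C; then P(OEt)3, toluene, 80 °C
Reagents that add atoms: triethyl phosphite, CCOP(OCC)OCC
Why: The allylic alcohol is brominated and the crude bromide converted by the Michaelis–Arbuzov reaction, SN2 attack of phosphorus at the primary carbon preserving the all-E polyene.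

**Step 15**
Reactants: 15 furanoid C15 aldehyde; 22 C15 phosphonate ester
Product: 24 ethyl (3R,5R,8R)-5,8-epoxy-3-hydroxy-5,8-dihydro-8'-apo-β-caroten-8'-oate (all-E), via sodium phosphonate 23 (not isolated)
Conditions: NaN(SiMe3)2 (1.25 equiv), 22 (1.3 equiv), THF, −78 °C; then 15, −78 → 0 °C
Reagents that add atoms: none
Why: Horner–Wadsworth–Emmons coupling of the preformed, weakly basic polyenyl phosphonate anion with the enal should form the C11=C12 bond E-selectively without deprotonating the C3 hydroxyl or C8–H, so C8 is not epimerised.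

**Step 16**
Reactants: 24 C30 ester
Product: 25 (3R,5R,8R)-5,8-epoxy-5,8-dihydro-8'-apo-β-carotene-3,8'-diol (all-E)
Conditions: i-Bu2AlH (3.5 equiv), THF, −78 °C; aq. potassium sodium tartrate work-up
Reagents that add atoms: none
Why: Aluminium hydride reduction takes the conjugated ester to the allylic alcohol at low temperature in a coordinating solvent that tempers the Lewis acidity of aluminium toward the allylic ring ether.

**Step 17**
Reactants: 25 C30 diol
Product: 26 target, (3R,5R,8R)-5,8-epoxy-3-hydroxy-5,8-dihydro-8'-apo-β-caroten-8'-al (all-E)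
Conditions: MnO2, CH2Cl2, rt, dark
Reagents that add atoms: none
Why: MnO2 oxidation is selective for the polyenylic primary alcohol over the saturated secondary C3 hydroxyl and is neutral, so the furanoid C8 centre should survive.

**Compound list**

1 | ketoisophorone (2,6,6-trimethylcyclohex-2-ene-1,4-dione) | CC1=CC(=O)CC(C)(C)C1=O | starting material
2 | (4R)-4-hydroxy-2,6,6-trimethylcyclohex-2-en-1-one ((R)-phorenol) | O=C1C(C)=C[C@H](O)CC1(C)C | intermediate
3 | (4R)-2,6,6-trimethyl-4-(triethylsilyloxy)cyclohex-2-en-1-one | O=C1C(C)=C[C@H](O[Si](CC)(CC)CC)CC1(C)C | intermediate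
4 | lithium (4S)-2,6,6-trimethyl-4-(triethylsilyloxy)cyclohex-1-en-1-olate | [Li+].[O-]C1=C(C)C[C@H](O[Si](CC)(CC)CC)CC1(C)C | intermediate
5 | (4S)-2,6,6-trimethyl-4-(triethylsilyloxy)cyclohex-1-en-1-yl trifluoromethanesulfonate | O=S(=O)(OC1=C(C)C[C@H](O[Si](CC)(CC)CC)CC1(C)C)C(F)(F)F | intermediate
6 | (2E)-3-methylpent-2-en-4-yn-1-ol | C#C/C(C)=C/CO | starting material
7 | tert-butyl{[(2E)-3-methylpent-2-en-4-yn-1-yl]oxy}diphenylsilane | C#C/C(C)=C/CO[Si](c1ccccc1)(c1ccccc1)C(C)(C)C | intermediate
8 | triethyl{[(1S)-4-[(3E)-5-(tert-butyldiphenylsilyloxy)-3-methylpent-3-en-1-yn-1-yl]-3,5,5-trimethylcyclohex-3-en-1-yl]oxy}silane | CC(C)(C)[Si](OC/C=C(\C)C#CC1=C(C)C[C@H](O[Si](CC)(CC)CC)CC1(C)C)(c2ccccc2)c3ccccc3 | intermediate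
9 | (1S)-4-[(3E)-5-(tert-butyldiphenylsilyloxy)-3-methylpent-3-en-1-yn-1-yl]-3,5,5-trimethylcyclohex-3-en-1-ol | CC(C)(C)[Si](OC/C=C(\C)C#CC1=C(C)C[C@H](O)CC1(C)C)(c2ccccc2)c3ccccc3 | intermediate
10 | (1R,3R,6R)-6-[(3E)-5-(tert-butyldiphenylsilyloxy)-3-methylpent-3-en-1-yn-1-yl]-1,5,5-trimethyl-7-oxabicyclo[4.1.0]heptan-3-ol | CC(C)(C)[Si](OC/C=C(\C)C#C[C@@]12O[C@]1(C)C[C@H](O)CC2(C)C)(c3ccccc3)c4ccccc4 | intermediate
11 | 1-O-[diethoxy(methyl)silyl] ether of 12 (silylated at the tertiary C5 oxygen; aS axis) | [H]C(/C(C)=C/CO[Si](c2ccccc2)(c3ccccc3)C(C)(C)C)=[C@@]=C1C(C)(C)C[C@@H](O)C[C@@]1(C)O[Si](C)(OCC)OCC | intermediate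
12 | (1R,3R)-6-[(3E)-5-(tert-butyldiphenylsilyloxy)-3-methylpenta-1,3-dien-1-ylidene]-1,5,5-trimethylcyclohexane-1,3-diol, aS axis | [H]C(/C(C)=C/CO[Si](c2ccccc2)(c3ccccc3)C(C)(C)C)=[C@@]=C1C(C)(C)C[C@@H](O)C[C@@]1(C)O | intermediate
13 | (2R,6R,7aR)-2-[(2E)-4-(tert-butyldiphenylsilyloxy)but-2-en-2-yl]-4,4,7a-trimethyl-2,4,5,6,7,7a-hexahydro-1-benzofuran-6-ol | CC(C)(C)[Si](OC/C=C(\C)[C@H]1C=C2C(C)(C)C[C@@H](O)C[C@@]2(C)O1)(c3ccccc3)c4ccccc4 | intermediate
14 | (2R,6R,7aR)-2-[(2E)-4-hydroxybut-2-en-2-yl]-4,4,7a-trimethyl-2,4,5,6,7,7a-hexahydro-1-benzofuran-6-ol | OC/C=C(\C)[C@H]1C=C2C(C)(C)C[C@@H](O)C[C@@]2(C)O1 | intermediate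
15 | (2E)-3-[(2R,6R,7aR)-6-hydroxy-4,4,7a-trimethyl-2,4,5,6,7,7a-hexahydro-1-benzofuran-2-yl]but-2-enal | O=C/C=C(\C)[C@H]1C=C2C(C)(C)C[C@@H](O)C[C@@]2(C)O1 | intermediate
16 | (2E,4E,6E)-2,7-dimethylocta-2,4,6-trienedial | O=C/C(C)=C/C=C/C=C(C)/C=O | starting material
17 | ethyl (2E)-4-(diethoxyphosphoryl)-2-methylbut-2-enoate | CCOC(=O)/C(C)=C/CP(=O)(OCC)OCC | starting material
18 | sodium salt (phosphonate carbanion) of 17 | [Na+].CCOC(=O)/C(C)=C/[CH-]P(=O)(OCC)OCC | intermediate
19 | ethyl (2E,4E,6E,8E,10E)-2,6,11-trimethyl-12-oxododeca-2,4,6,8,10-pentaenoate | CCOC(=O)/C(C)=C/C=C/C(C)=C/C=C/C=C(C)/C=O | intermediate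
20 | ethyl (2E,4E,6E,8E,10E)-12-hydroxy-2,6,11-trimethyldodeca-2,4,6,8,10-pentaenoate | CCOC(=O)/C(C)=C/C=C/C(C)=C/C=C/C=C(C)/CO | intermediate
21 | ethyl (2E,4E,6E,8E,10E)-12-bromo-2,6,11-trimethyldodeca-2,4,6,8,10-pentaenoate | CCOC(=O)/C(C)=C/C=C/C(C)=C/C=C/C=C(C)/CBr | intermediate
22 | ethyl (2E,4E,6E,8E,10E)-12-(diethoxyphosphoryl)-2,6,11-trimethyldodeca-2,4,6,8,10-pentaenoate | CCOC(=O)/C(C)=C/C=C/C(C)=C/C=C/C=C(C)/CP(=O)(OCC)OCC | intermediate
23 | sodium salt (phosphonate carbanion) of 22 | [Na+].CCOC(=O)/C(C)=C/C=C/C(C)=C/C=C/C=C(C)/[CH-]P(=O)(OCC)OCC | intermediate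
24 | ethyl (3R,5R,8R)-5,8-epoxy-3-hydroxy-5,8-dihydro-8'-apo-β-caroten-8'-oate (all-E) | CCOC(=O)/C(C)=C/C=C/C(C)=C/C=C/C=C(C)/C=C/C=C(\C)[C@H]1C=C2C(C)(C)C[C@@H](O)C[C@@]2(C)O1 | intermediate
25 | (3R,5R,8R)-5,8-epoxy-5,8-dihydro-8'-apo-β-carotene-3,8'-diol (all-E) | OC/C(C)=C/C=C/C(C)=C/C=C/C=C(C)/C=C/C=C(\C)[C@H]1C=C2C(C)(C)C[C@@H](O)C[C@@]2(C)O1 | intermediate
26 | (3R,5R,8R)-5,8-epoxy-3-hydroxy-5,8-dihydro-8'-apo-β-caroten-8'-al (all-E) | C\C(C=O)=C/C=C/C(C)=C/C=C/C=C(C)/C=C/C=C(\C)[C@H]1C=C2C(C)(C)C[C@@H](O)C[C@@]2(C)O1 | target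

**Step count.** Total: 17 steps. Longest linear sequence: 13 steps (steps 1–3, 5–11, 15–17).

**Steps most likely to fail**

1. Step 8 (copper hydride SN2' reduction). What may go wrong: hydrocupration in the opposite regiochemical sense (copper at C8), further reduction of the conjugated enyne or of the vinylallene, or partial loss of the anti course, so that the axis forms as a mixture. The fallback abandons the allene and uses the classical acid-catalysed epoxide-to-furanoid rearrangement; it sets out from 5 and 7 and comes back at 13. Hydroboration of 7 with pinacolborane and Cp2Zr(H)Cl (cat.) would give the dienylboronate F1. Suzuki–Miyaura coupling of F1 with 5 (Pd(PPh3)4, K3PO4, dioxane/H2O, 60 °C) would give the triene bis-silyl ether F2. Pyridinium p-toluenesulfonate in MeOH would give the trienol F3, and VO(acac)2/t-BuOOH the syn-epoxide F4. Catalytic camphorsulfonic acid in CH2Cl2 at 0 °C would then ionise the C6–O bond and let the C5 oxygen add to C8. This should give 13 together with its C8 epimer F5; the two are separated by chromatography and F5 is re-equilibrated with the same acid.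

2. Step 9 (gold cycloisomerisation). What may go wrong: gold-promoted reionisation of the doubly allylic C8–O bond with erosion of configuration at C8, or competing cyclisation of the vinylallene through carbon. The fallback replaces catalysis by a stoichiometric electrophile and a reduction; it sets out from 12 and comes back at 13. Iodoetherification with N-iodosuccinimide (NaHCO3, CH2Cl2, 0 °C) should close the same ring in the 5-endo mode with the same axis-to-centre transfer and give the vinyl iodide F6. Reduction of F6 with Bu3SnH and Pd(PPh3)4 (cat.) in THF then replaces iodine by hydrogen.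

3. Step 15 (fragment coupling). What may go wrong: base-induced γ-deprotonation of the enal with loss of configuration at C8 or ring opening, or poor E/Z control at C11=C12. The fallback reverses the polarity of the coupling; it sets out from 14 and comes back at 24. CBr4/PPh3 (Appel reaction, CH2Cl2, −30 °C) should convert the primary allylic hydroxyl of 14 into the allylic bromide F7, and PPh3 in toluene would give the phosphonium bromide F8. Wittig reaction of F8 with aldehyde 19 in EtOH, with 1,2-epoxybutane as hydrogen bromide acceptor (no free strong base), followed by thermal Z-to-E equilibration of the C11=C12 bond, should give 24.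

**Further compounds**

F1 | step 8 | tert-butyl{[(2E,4E)-3-methyl-5-(4,4,5,5-tetramethyl-1,3,2-dioxaborolan-2-yl)penta-2,4-dien-1-yl]oxy}diphenylsilane | CC(C)(C)[Si](OC/C=C(C)/C=C/B1OC(C)(C)C(C)(C)O1)(c2ccccc2)c3ccccc3
F2 | step 8 | triethyl{[(1S)-4-[(1E,3E)-5-(tert-butyldiphenylsilyloxy)-3-methylpenta-1,3-dien-1-yl]-3,5,5-trimethylcyclohex-3-en-1-yl]oxy}silane | CC(C)(C)[Si](OC/C=C(C)/C=C/C1=C(C)C[C@H](O[Si](CC)(CC)CC)CC1(C)C)(c2ccccc2)c3ccccc3
F3 | step 8 | (1S)-4-[(1E,3E)-5-(tert-butyldiphenylsilyloxy)-3-methylpenta-1,3-dien-1-yl]-3,5,5-trimethylcyclohex-3-en-1-ol | CC(C)(C)[Si](OC/C=C(C)/C=C/C1=C(C)C[C@H](O)CC1(C)C)(c2ccccc2)c3ccccc3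
F4 | step 8 | (1R,3R,6S)-6-[(1E,3E)-5-(tert-butyldiphenylsilyloxy)-3-methylpenta-1,3-dien-1-yl]-1,5,5-trimethyl-7-oxabicyclo[4.1.0]heptan-3-ol | CC(C)(C)[Si](OC/C=C(C)/C=C/[C@@]12O[C@]1(C)C[C@H](O)CC2(C)C)(c3ccccc3)c4ccccc4
F5 | step 8 | (2S,6R,7aR)-2-[(2E)-4-(tert-butyldiphenylsilyloxy)but-2-en-2-yl]-4,4,7a-trimethyl-2,4,5,6,7,7a-hexahydro-1-benzofuran-6-ol (C8 epimer of 13) | CC(C)(C)[Si](OC/C=C(\C)[C@@H]1C=C2C(C)(C)C[C@@H](O)C[C@@]2(C)O1)(c3ccccc3)c4ccccc4
F6 | step 9 | (2S,6R,7aR)-2-[(2E)-4-(tert-butyldiphenylsilyloxy)but-2-en-2-yl]-3-iodo-4,4,7a-trimethyl-2,4,5,6,7,7a-hexahydro-1-benzofuran-6-ol (3-iodo derivative of 13, same spatial arrangement) | CC(C)(C)[Si](OC/C=C(\C)[C@H]1C(I)=C2C(C)(C)C[C@@H](O)C[C@@]2(C)O1)(c3ccccc3)c4ccccc4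
F7 | step 15 | (2R,6R,7aR)-2-[(2E)-4-bromobut-2-en-2-yl]-4,4,7a-trimethyl-2,4,5,6,7,7a-hexahydro-1-benzofuran-6-ol | BrC/C=C(\C)[C@H]1C=C2C(C)(C)C[C@@H](O)C[C@@]2(C)O1
F8 | step 15 | {(2E)-3-[(2R,6R,7aR)-6-hydroxy-4,4,7a-trimethyl-2,4,5,6,7,7a-hexahydro-1-benzofuran-2-yl]but-2-en-1-yl}triphenylphosphonium bromide | [Br-].C(/C=C(\C)[C@H]1C=C2C(C)(C)C[C@@H](O)C[C@@]2(C)O1)[P+](c3ccccc3)(c4ccccc4)c5ccccc5
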